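Ring A, the acylphloroglucinol, is opened at the bond between its acyl-bearing carbon and a neighbouring C–OH carbon. This turns the arene into a linear tetraketide, a methyl 3,5,7-trioxodecanoate: chain C2 and C4 (the ring carbons that hold the two pyranonylmethyl arms) and C6 sit between carbonyls, matching the alternating C/C–OH pattern of ring A. A single Claisen closure of C6 onto ester carbon C1 makes that bond and the benzene ring and leaves the (R)-2-methylbutanoyl group outside the ring. In the precursor's synthesis C7 is masked as a dioxolane, so that only C2 and C4 are doubly activated when both O-methylated pyranone arms go on.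

Key step: step 10

Assumption: chain positions C1–C10 are numbered as in the decanoate precursor (C1 ester carbon, C8 the stereocentre); the silyl enol ether is used as an E/Z mixture and the armed chain compounds as mixtures of C2/C4 epimers and enol tautomers, all of which converge at aromatisation.

Step 1
Reactants: 1 3-pentanone
Product: 2 3-(trimethylsilyloxy)pent-2-ene (E/Z mixture)
Conditions: TMSOTf, Et3N, CH2Cl2, 0 °C
Reagents that add atoms: trimethylsilyl trifluoromethanesulfonate, C[Si](C)(C)OS(=O)(=O)C(F)(F)F
Why: Silyl enol ether formation from a symmetrical ketone with a silyl triflate and a tertiary amine has only one possible regiochemical outcome, and the alkene geometry is of no consequence for the annulation that follows.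

Step 2
Reactants: 2 3-(trimethylsilyloxy)pent-2-ene; 3 malonyl dichloride
Product: 4 6-ethyl-4-hydroxy-5-methyl-2H-pyran-2-one
Conditions: Et2O, −78 °C → rt
Reagents that add atoms: none
Why: This is the known pyranone annulation of ketone silyl enol ethers with malonyl dichloride, in which C-acylation at the enol ether carbon (former C2 of the ketone) is followed by O-acylation of the new enol by the second acid chloride, so the ethyl group ends at C6, the methyl at C5 and C3 stays unsubstituted.

Step 3
Reactants: 4 6-ethyl-4-hydroxy-5-methyl-2H-pyran-2-one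
Product: 5 6-ethyl-4-methoxy-5-methyl-2H-pyran-2-one
Conditions: Me2SO4, K2CO3, acetone, reflux
Reagents that add atoms: dimethyl sulfate, COS(=O)(=O)OC
Why: Williamson-type O-methylation of the acidic 4-hydroxyl with dimethyl sulfate and K2CO3 in acetone is the standard entry to 4-methoxy-2-pyranones and removes the acidic, nucleophilic enol before the ring and the chain are elaborated.

Step 4
Reactants: 5 6-ethyl-4-methoxy-5-methyl-2H-pyran-2-one
Product: 6 3-(chloromethyl)-6-ethyl-4-methoxy-5-methyl-2H-pyran-2-one
Conditions: (CH2O)n, HCl (g), ZnCl2 (cat.), 1,4-dioxane, 50 °C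
Reagents that add atoms: paraformaldehyde (formaldehyde), C=O; hydrogen chloride, Cl
Why: Blanc chloromethylation should take place at C3, the only free ring position and the enol-ether-like carbon at which 4-methoxy-2-pyranones undergo electrophilic substitution, with the excess of formaldehyde and HCl holding back a second arylation of the benzylic-type chloride.

Step 5
Reactants: 7 (R)-2-methylbutanoic acid; 8 Meldrum's acid (2,2-dimethyl-1,3-dioxane-4,6-dione)
Product: 10 (4R)-N-methoxy-N,4-dimethyl-3-oxohexanamide, via acyl Meldrum's acid 9 (not isolated)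
Conditions: 8, DCC, DMAP, CH2Cl2, 0 °C → rt; then MeNHOMe·HCl, Et3N, PhMe, 80 °C
Reagents that add atoms: N,O-dimethylhydroxylamine hydrochloride, CNOC.Cl
Why: Carbodiimide-mediated C-acylation of Meldrum's acid followed by thermal loss of acetone and CO2 to an acylketene that is captured by the hydroxylamine is a standard two-carbon homologation of an acid to a β-keto amide, and its nearly neutral conditions should leave the α-stereocentre intact.

Step 6
Reactants: 10 (4R)-N-methoxy-N,4-dimethyl-3-oxohexanamide
Product: 11 2-{2-[(2R)-butan-2-yl]-1,3-dioxolan-2-yl}-N-methoxy-N-methylacetamide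
Conditions: TMSOCH2CH2OTMS, TMSOTf (cat.), CH2Cl2, −78 → −20 °C
Reagents that add atoms: 1,2-bis(trimethylsilyloxy)ethane, C[Si](C)(C)OCCO[Si](C)(C)C
Why: Dioxolane formation with the bis-silyl ether of ethylene glycol under catalytic TMSOTf (silyl-triflate-catalysed ketalisation) runs under kinetic control at low temperature and is suited to hindered ketones, so C7 should be masked without enol ether formation toward the adjacent stereocentre.

Step 7
Reactants: 12 methyl acetoacetate; 11 2-{2-[(2R)-butan-2-yl]-1,3-dioxolan-2-yl}-N-methoxy-N-methylacetamide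
Product: 13 methyl 6-{2-[(2R)-butan-2-yl]-1,3-dioxolan-2-yl}-3,5-dioxohexanoate
Conditions: 12 (1.5 equiv), LiN(iPr)2 (3.1 equiv), THF, −78 → 0 °C; then 11, −78 → 0 °C; aq. NH4Cl
Reagents that add atoms: none
Why: γ-Acylation of a β-keto ester 1,3-dianion with a Weinreb amide stops at the chelated tetrahedral adduct until work-up and so should deliver the 3,5-diketo ester cleanly, while the ketal carbon next to the stereocentre cannot enolise.

Step 8
Reactants: 13 methyl 6-{2-[(2R)-butan-2-yl]-1,3-dioxolan-2-yl}-3,5-dioxohexanoate; 6 3-(chloromethyl)-6-ethyl-4-methoxy-5-methyl-2H-pyran-2-one (2.2 equiv)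
Product: 14 methyl 6-{2-[(2R)-butan-2-yl]-1,3-dioxolan-2-yl}-2,4-bis[(6-ethyl-4-methoxy-5-methyl-2-oxo-2H-pyran-3-yl)methyl]-3,5-dioxohexanoate
Conditions: LiN(iPr)2 (2.1 equiv), THF, −78 → 0 °C; then 6, n-Bu4NI (cat.), DMPU, −78 °C → rt
Reagents that add atoms: none
Why: With C7 masked, C2 and C4 are the only doubly activated carbons, so the 2,4-dianion should be C-alkylated (SN2 alkylation of β-dicarbonyl enolates) once at the more basic ester-flanked C2 and then, as the remaining diketonate, once at C4 by the activated primary chloride, the pyranones meeting strong base only in the form of the electrophile.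

Step 9
Reactants: 14 methyl 6-{2-[(2R)-butan-2-yl]-1,3-dioxolan-2-yl}-2,4-bis[(6-ethyl-4-methoxy-5-methyl-2-oxo-2H-pyran-3-yl)methyl]-3,5-dioxohexanoate
Product: 15 methyl (8R)-2,4-bis[(6-ethyl-4-methoxy-5-methyl-2-oxo-2H-pyran-3-yl)methyl]-8-methyl-3,5,7-trioxodecanoate
Conditions: 2 M HCl, THF, 0 °C → rt
Reagents that add atoms: water, O
Why: Acid-catalysed ketal hydrolysis should unmask the C7 ketone under conditions that the 4-methoxy-2-pyranones tolerate, and because the oxocarbenium ion is trapped by water or loses a proton from C6 toward the conjugated enol, C8 is expected to keep its configuration.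

Step 10
Reactants: 15 methyl (8R)-2,4-bis[(6-ethyl-4-methoxy-5-methyl-2-oxo-2H-pyran-3-yl)methyl]-8-methyl-3,5,7-trioxodecanoate
Product: 16 3,3'-{[2,4,6-trihydroxy-5-[(2R)-2-methylbutanoyl]-1,3-phenylene]bis(methylene)}bis(6-ethyl-4-methoxy-5-methyl-2H-pyran-2-one)
Conditions: Mg(OMe)2 (excess), MeOH, rt → reflux; then 1 M HCl, 0 °C
Reagents that add atoms: none
Why: Mg(OMe)2 turns 15 into a Mg2+-chelated polyenolate in which the C6 carbanion, flanked by the C5 and C7 carbonyls, adds to ester carbon C1, methoxide is expelled, and the resulting 2-acylcyclohexane-1,3,5-trione tautomerises to the aromatic triol, whose phenoxide removes the product from all equilibria. The closest known reaction is the Claisen (Dieckmann-type) cyclisation of 3,5,7-triketo esters and of the corresponding tetraketide lactones to acylphloroglucinols with Mg(OMe)2, and the present chain differs only by its two C-substituents. Ring A closes in a 6-exo-trig mode through the new C1–C6 bond. No stereocentre is formed, since C2 and C4 end as sp2 ring carbons, and C8 should survive because base is consumed at the doubly activated C2, C4 and C6 and the ketone is afterwards part of a phenoxide-conjugated system. The step needs Claisen closure to prevail over aldol closure (C2 onto C7) and over lactonisation (O5 onto C1): the arm at C2 makes an aldol adduct quaternary and unable to aromatise, the branch at C8 shields the C7 carbonyl, and a pyranone formed by lactonisation is reopened by methoxide. The O-methylated pyranone arms can neither depart as enolates nor form methylene-dione acceptors, so the two CH2 bridges should not migrate under the basic conditions.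

Step 11
Reactants: 16 3,3'-{[2,4,6-trihydroxy-5-[(2R)-2-methylbutanoyl]-1,3-phenylene]bis(methylene)}bis(6-ethyl-4-methoxy-5-methyl-2H-pyran-2-one)
Product: 17 3,3'-{[2,4,6-trihydroxy-5-[(2R)-2-methylbutanoyl]-1,3-phenylene]bis(methylene)}bis(6-ethyl-4-hydroxy-5-methyl-2H-pyran-2-one) (CNP0174567.1)
Conditions: BBr3 (excess), CH2Cl2, −78 → 0 °C; then H2O
Reagents that add atoms: none
Why: Lewis-acid ether cleavage with BBr3, which binds the pyranone carbonyl and lets bromide attack the methyl group of the vinylogous ester, should free both 4-hydroxyls at low temperature without touching the lactones, the aryl ketone or the stereocentre, and hydrolytic work-up then releases the borate-bound phenols.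

Compound list
1 | 3-pentanone | CCC(=O)CC | starting material
2 | 3-(trimethylsilyloxy)pent-2-ene (E/Z mixture) | CC=C(CC)O[Si](C)(C)C | intermediate
3 | malonyl dichloride | O=C(Cl)CC(=O)Cl | starting material
4 | 6-ethyl-4-hydroxy-5-methyl-2H-pyran-2-one | CCc1oc(=O)cc(O)c1C | intermediate
5 | 6-ethyl-4-methoxy-5-methyl-2H-pyran-2-one | CCc1oc(=O)cc(OC)c1C | intermediate
6 | 3-(chloromethyl)-6-ethyl-4-methoxy-5-methyl-2H-pyran-2-one | CCc1oc(=O)c(CCl)c(OC)c1C | intermediate
7 | (R)-2-methylbutanoic acid | OC(=O)[C@H](C)CC | starting material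
8 | Meldrum's acid (2,2-dimethyl-1,3-dioxane-4,6-dione) | CC1(C)OC(=O)CC(=O)O1 | starting material
9 | 2,2-dimethyl-5-[(2R)-2-methylbutanoyl]-1,3-dioxane-4,6-dione (acyl Meldrum's acid) | CC1(C)OC(=O)C(C(=O)[C@H](C)CC)C(=O)O1 | intermediate
10 | (4R)-N-methoxy-N,4-dimethyl-3-oxohexanamide | CON(C)C(=O)CC(=O)[C@H](C)CC | intermediate
11 | 2-{2-[(2R)-butan-2-yl]-1,3-dioxolan-2-yl}-N-methoxy-N-methylacetamide | CON(C)C(=O)CC1(OCCO1)[C@H](C)CC | intermediate
12 | methyl acetoacetate | CC(=O)CC(=O)OC | starting material
13 | methyl 6-{2-[(2R)-butan-2-yl]-1,3-dioxolan-2-yl}-3,5-dioxohexanoate | COC(=O)CC(=O)CC(=O)CC1(OCCO1)[C@H](C)CC | intermediate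
14 | methyl 6-{2-[(2R)-butan-2-yl]-1,3-dioxolan-2-yl}-2,4-bis[(6-ethyl-4-methoxy-5-methyl-2-oxo-2H-pyran-3-yl)methyl]-3,5-dioxohexanoate | COC(=O)C(Cc1c(OC)c(C)c(CC)oc1=O)C(=O)C(Cc1c(OC)c(C)c(CC)oc1=O)C(=O)CC1(OCCO1)[C@H](C)CC | intermediate
15 | methyl (8R)-2,4-bis[(6-ethyl-4-methoxy-5-methyl-2-oxo-2H-pyran-3-yl)methyl]-8-methyl-3,5,7-trioxodecanoate | COC(=O)C(Cc1c(OC)c(C)c(CC)oc1=O)C(=O)C(Cc1c(OC)c(C)c(CC)oc1=O)C(=O)CC(=O)[C@H](C)CC | intermediate
16 | 3,3'-{[2,4,6-trihydroxy-5-[(2R)-2-methylbutanoyl]-1,3-phenylene]bis(methylene)}bis(6-ethyl-4-methoxy-5-methyl-2H-pyran-2-one) | CCc1oc(=O)c(Cc2c(O)c(Cc3c(OC)c(C)c(CC)oc3=O)c(O)c(C(=O)[C@H](C)CC)c2O)c(OC)c1C | intermediate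
17 | 3,3'-{[2,4,6-trihydroxy-5-[(2R)-2-methylbutanoyl]-1,3-phenylene]bis(methylene)}bis(6-ethyl-4-hydroxy-5-methyl-2H-pyran-2-one) | CCc1oc(=O)c(Cc2c(O)c(Cc3c(O)c(C)c(CC)oc3=O)c(O)c(C(=O)[C@H](C)CC)c2O)c(O)c1C | target

Total step count: 11
Longest linear sequence: 8 steps (steps 1, 2, 3, 4, 8, 9, 10 and 11, from 3-pentanone)

Steps most likely to fail

Step 10. Methoxide may cleave the C2- and C4-substituted β-dicarbonyl units by retro-Claisen fragmentation, or open the pyranone rings, faster than C6 attacks the hindered and largely enolised ester. The fallback gives up the chain folding and builds on a preformed arene. It sets out from 7 and 6: direct Friedel–Crafts acylation of phloroglucinol with 7 in BF3·OEt2 at 80 °C should give (2R)-2-methyl-1-(2,4,6-trihydroxyphenyl)butan-1-one F1. Twofold C-alkylation of its phenoxide at the two free ring carbons with 6 (NaOMe, MeOH, 0 °C → rt) then comes back to the route at 16.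

Step 8. O-alkylation of the diketonate, and proton transfer between mono- and dialkylated enolates that places two arms on one carbon, may erode the one-arm-per-carbon outcome. The fallback fixes each arm before the diketone exists and sets out from 12 and 6. γ-Alkylation of the dianion of 12 (LiN(iPr)2, THF) with 6 should give methyl 5-(6-ethyl-4-methoxy-5-methyl-2-oxo-2H-pyran-3-yl)-3-oxopentanoate F2. α-Alkylation of its monoanion (K2CO3, acetone) with 6 should give methyl 5-(6-ethyl-4-methoxy-5-methyl-2-oxo-2H-pyran-3-yl)-2-[(6-ethyl-4-methoxy-5-methyl-2-oxo-2H-pyran-3-yl)methyl]-3-oxopentanoate F3. γ-Acylation of the dianion of F3 with Weinreb amide 11 comes back to the route at 14; extra LiN(iPr)2 covers the acidic 6-ethyl groups of the pyranones, and one equivalent of 11 is used so that only the most basic chain carbanion is acylated.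

Step 4. The chloromethylated pyranone may alkylate unreacted 5 to a bis(pyranonyl)methane, or HCl may cleave the enol methyl ether. The fallback brings in the one-carbon unit as an aldehyde and sets out from 4. Vilsmeier–Haack chloroformylation (POCl3, DMF) should give 4-chloro-6-ethyl-5-methyl-2-oxo-2H-pyran-3-carbaldehyde F4. Addition–elimination with NaOMe in MeOH at 0 °C should give 6-ethyl-4-methoxy-5-methyl-2-oxo-2H-pyran-3-carbaldehyde F5. 1,2-Reduction (NaBH4, CeCl3·7H2O, MeOH) should give 6-ethyl-3-(hydroxymethyl)-4-methoxy-5-methyl-2H-pyran-2-one F6, and SOCl2 in CH2Cl2 comes back to the route at 6.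

Further compounds
F1 | step 10 | (2R)-2-methyl-1-(2,4,6-trihydroxyphenyl)butan-1-one | Oc1cc(O)c(C(=O)[C@H](C)CC)c(O)c1
F2 | step 8 | methyl 5-(6-ethyl-4-methoxy-5-methyl-2-oxo-2H-pyran-3-yl)-3-oxopentanoate | COC(=O)CC(=O)CCc1c(OC)c(C)c(CC)oc1=O
F3 | step 8 | methyl 5-(6-ethyl-4-methoxy-5-methyl-2-oxo-2H-pyran-3-yl)-2-[(6-ethyl-4-methoxy-5-methyl-2-oxo-2H-pyran-3-yl)methyl]-3-oxopentanoate | COC(=O)C(Cc1c(OC)c(C)c(CC)oc1=O)C(=O)CCc1c(OC)c(C)c(CC)oc1=O
F4 | step 4 | 4-chloro-6-ethyl-5-methyl-2-oxo-2H-pyran-3-carbaldehyde | CCc1oc(=O)c(C=O)c(Cl)c1C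
F5 | step 4 | 6-ethyl-4-methoxy-5-methyl-2-oxo-2H-pyran-3-carbaldehyde | CCc1oc(=O)c(C=O)c(OC)c1C
F6 | step 4 | 6-ethyl-3-(hydroxymethyl)-4-methoxy-5-methyl-2H-pyran-2-one | CCc1oc(=O)c(CO)c(OC)c1C
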